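**Strategy.** The cyclobutane is cut by a retro-[2+2] into two molecules of (Z)-ligustilide, and the plan then rests on the carbocycle C3a–C4–C5–C6–C7–C7a of that monomer. With C3a=C7a and C6=C7 this ring is a cyclohexa-1,3-diene, the retron of a hexatriene. The key step builds it in one flask from an acyclic enynoate and acrolein: a deconjugative α-aldol condensation forges C7–C7a (as the central triene alkene) and a 6π-electrocyclization closes C4–C5. The pentynyl arm is the masked butylidene lactone. A catalyst-controlled head-to-head photodimerization then sets all four stereocentres in one event.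

Key step: step 2

Remark: phthalide numbering is used (C1 lactone carbonyl, C3 butylidene-bearing carbon, C8 exocyclic alkene carbon, C3a/C7a ring-fusion carbons). In the dimer the unprimed unit is the one whose C3a and C7a lie in the cyclobutane; the primed unit contributes C6′ and C7′.

Assumption: ethyl (2Z)-3-iodobut-2-enoate (1) is taken as a catalogue compound.

Assumption: the sense of induction of the chiral Lewis acid in step 5 cannot be assigned in advance; the (S)-prolinol-derived catalyst is written, and its mirror image is to be used if the opposite series results.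

Step 1
Reactants: 1 ethyl (2Z)-3-iodobut-2-enoate; 2 pent-1-yne
Product: 3 ethyl (2Z)-3-methyloct-2-en-4-ynoate
Conditions: PdCl2(PPh3)2 (2 mol %), CuI (4 mol %), Et3N, THF, 23 °C
Reagents that add atoms: pent-1-yne (2), C#CCCC
Why: Sonogashira coupling of a (Z)-β-iodoenoate is stereoretentive, so the ester should stay cis to the new pentynyl arm and trans to the methyl group.

Step 2
Reactants: 3 ethyl (2Z)-3-methyloct-2-en-4-ynoate; 4 acrolein
Product: 9 ethyl 2-(pent-1-yn-1-yl)cyclohexa-1,5-diene-1-carboxylate, via lithium dienolate 5 (not isolated), via lithium aldolate 6 (not isolated), via allylic mesylate 7 (not isolated), via triene 8 (not isolated)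
Conditions: LiN(iPr)2, THF/DMPU, −78 °C; acrolein, −78 °C; MsCl, then Et3N, −78 → 23 °C; toluene, BHT, 90 °C
Reagents that add atoms: acrolein (4), C=CC=O
Why: LiN(iPr)2 should remove a proton from the γ-methyl group of 3 to give the cross-conjugated dienolate 5, which adds through its α-carbon to the carbonyl group of acrolein (kinetic α- and 1,2-selectivity of lithium ester dienolates at −78 °C) and so forms C7–C7a in aldolate 6. Mesylation to 7 and Et3N-induced E1cB elimination turn this bond into the central alkene of triene 8, and thermal disrotatory 6π-electrocyclization then forms C4–C5 and leaves C7–C7a as the single bond between C6=C7 and C3a=C7a. The closest known reaction type is the aldol (Knoevenagel-type) condensation/6π-electrocyclization sequence used as a formal [3+3] synthesis of cyclohexa-1,3-dienes. The only ring closed is the six-membered carbocycle, in the hexatriene-to-cyclohexadiene electrocyclic mode, and no stereocentre is created. The step needs site-selective deprotonation, α-attack and the (2E) triene: the pentynyl arm offers no position as acidic as the γ-methyl group (a butylidene lactone would instead give an aromatic furanolate), and the elimination should favour the isomer with the vinyl group trans to the ester, which is the one able to cyclise.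

Step 3
Reactants: 9 ethyl 2-(pent-1-yn-1-yl)cyclohexa-1,5-diene-1-carboxylate
Product: 10 2-(pent-1-yn-1-yl)cyclohexa-1,5-diene-1-carboxylic acid
Conditions: LiOH·H2O, THF/MeOH/H2O (degassed), 23 °C; then 1 M HCl to pH 3
Reagents that add atoms: lithium hydroxide, [Li+].[OH-]
Why: Saponification at the acyl carbon should leave the alkyne and the 1,3-diene untouched, provided air is excluded to prevent aromatisation.

Step 4
Reactants: 10 2-(pent-1-yn-1-yl)cyclohexa-1,5-diene-1-carboxylic acid
Product: 11 (Z)-ligustilide, (3Z)-3-butylidene-4,5-dihydro-2-benzofuran-1(3H)-one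
Conditions: Ag2CO3 (5 mol %), toluene, 23 °C, dark
Reagents that add atoms: none
Why: Silver-catalysed 5-exo-dig cycloisomerisation of a (Z)-2-en-4-ynoic acid adds carboxylate and silver anti across the alkyne, and protodeargentation with retention should place the propyl group cis to the ring oxygen (Z).

Step 5
Reactants: 11 (Z)-ligustilide (two molecules)
Product: 12 (3aR,7aS,6′S,7′R)-(3Z,3′Z)-3a.7′,7a.6′-diligustilide (the target)
Conditions: oxazaborolidine from (S)-α,α-bis(3,5-dimethylphenyl)prolinol and 2,4,6-trifluorophenylboronic acid, activated with AlBr3 (50 mol %), hν (395 nm), CH2Cl2, −75 °C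
Reagents that add atoms: none
Why: Proposed new method: complexation of the lactone carbonyl of one molecule of 11 should shift its absorption to a wavelength at which free 11 is transparent, so that only the complex is excited; its enoate should bond through C7a to the least substituted alkene carbon C6′ of a free molecule, giving the 1,4-biradical stabilised as an oxygen-substituted allyl radical (C3a–C3=C8) and a pentadienyl radical (C7′ to C8′), which closes C3a–C7′ to the head-to-head cyclobutane; both ring fusions are necessarily cis, the incoming carbocycle should lie over the flat butenolide and away from the puckered C4–C5 bridge, and the aryl group of the catalyst should shield one face of C3a=C7a and so fix all four stereocentres; the closest known reaction type is the chiral oxazaborolidine–AlBr3-catalysed enantioselective [2+2] photocycloaddition of cyclic enones and coumarins with alkenes.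

**Compound list**

1 | ethyl (2Z)-3-iodobut-2-enoate | CCOC(=O)/C=C(/C)I | starting material
2 | pent-1-yne | C#CCCC | starting material
3 | ethyl (2Z)-3-methyloct-2-en-4-ynoate | CCOC(=O)/C=C(/C)C#CCCC | intermediate
4 | acrolein (prop-2-enal) | C=CC=O | starting material
5 | lithium dienolate of 3 (lithium 1-ethoxy-3-methylideneoct-1-en-4-yn-1-olate) | CCOC([O-])=CC(=C)C#CCCC.[Li+] | intermediate (not isolated)
6 | lithium aldolate, lithium salt of ethyl 2-(1-hydroxyprop-2-en-1-yl)-3-methylideneoct-4-ynoate (diastereomer mixture) | CCOC(=O)C(C([O-])C=C)C(=C)C#CCCC.[Li+] | intermediate (not isolated)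
7 | allylic mesylate, ethyl 2-[1-(methanesulfonyloxy)prop-2-en-1-yl]-3-methylideneoct-4-ynoate | CCOC(=O)C(C(OS(C)(=O)=O)C=C)C(=C)C#CCCC | intermediate (not isolated)
8 | triene, ethyl (2E)-2-(hept-1-en-3-yn-2-yl)penta-2,4-dienoate | CCOC(=O)/C(C(=C)C#CCCC)=C/C=C | intermediate (not isolated)
9 | ethyl 2-(pent-1-yn-1-yl)cyclohexa-1,5-diene-1-carboxylate | CCOC(=O)C1=C(C#CCCC)CCC=C1 | intermediate
10 | 2-(pent-1-yn-1-yl)cyclohexa-1,5-diene-1-carboxylic acid | OC(=O)C1=C(C#CCCC)CCC=C1 | intermediate
11 | (Z)-ligustilide, (3Z)-3-butylidene-4,5-dihydro-2-benzofuran-1(3H)-one | CCC/C=C1\OC(=O)C2=C1CCC=C2 | intermediate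
12 | (3aR,7aS,6′S,7′R)-(3Z,3′Z)-3a.7′,7a.6′-diligustilide: cyclobutane from C3a=C7a of one unit and C6′=C7′ of the other (bonds C3a–C7′ and C7a–C6′), both ring fusions cis, carbocycle of the primed unit on the same cyclobutane face as the lactone ring of the unprimed unit, both butylidenes Z | CCC/C=C1\OC(=O)C2=C1CC[C@H]1[C@@H]2[C@]23CCC=C[C@]12C(=O)O/C3=C\CCC | target

**Total step count:** 5. **Longest linear sequence:** 5 steps (1 → 3 → 9 → 10 → 11 → 12).

**Steps most likely to fail**

1. Step 5 (proposed new method). Several processes may defeat it:
   - bonding of the excited complex at the exocyclic C3=C8 enol ether or at C6=C7 instead of C3a=C7a;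
   - head-to-tail closure of the biradical;
   - photochemical Z/E isomerisation of the butylidene groups;
   - an uncatalysed racemic background reaction;
   - Lewis-acid-induced oligomerisation of 11;
   - Cope rearrangement of the cis-1,2-dialkenylcyclobutane product if it is warmed.

   Fallback (known chemistry), from 11 back to 12: direct irradiation of 11 at high concentration (λ = 350 nm, degassed benzene, 10 °C) is the classical enoate–alkene [2+2] photocyclodimerisation. Among the cyclodimers it should give the racemic head-to-head dimer, that is 12 together with its mirror image ent-12 F1. Silica chromatography removes the constitutional isomers, and preparative HPLC on an amylose tris(3,5-dimethylphenylcarbamate) phase separates 12 from F1.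

2. Step 2 (key step). Possible failures:
   - γ-attack of the dienolate or 1,4-addition to acrolein;
   - anionic polymerisation of acrolein;
   - elimination to the (2Z) triene, which cannot cyclise;
   - Diels–Alder oligomerisation of the triene during heating.

   Fallback, from acrolein 4 back to 11, bypassing 9 and 10; it forms the same two bonds in one flask by a Stobbe condensation/6π-electrocyclization:
   - 4 and dimethyl itaconate (COC(=O)CC(=C)C(=O)OC) are condensed with KOtBu in tBuOH/THF at 0 → 23 °C to give, after acidification, the triene half-ester (3E)-3-(methoxycarbonyl)-2-methylidenehexa-3,5-dienoic acid F2.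
   - F2 carries the acid on the acceptor-activated hexatriene position and should electrocyclise on gentle warming (toluene, 60 °C) to 2-(methoxycarbonyl)cyclohexa-1,3-diene-1-carboxylic acid F3.
   - (COCl)2 with catalytic DMF in CH2Cl2 at 0 °C gives methyl 2-(chlorocarbonyl)cyclohexa-1,5-diene-1-carboxylate F4.
   - n-BuMgCl with Fe(acac)3 (3 mol %) in THF at −78 °C acylates to methyl 2-pentanoylcyclohexa-1,5-diene-1-carboxylate F5.
   - LiOH in THF/H2O followed by acidification gives the ring-closed keto acid 3-butyl-3-hydroxy-4,5-dihydro-2-benzofuran-1(3H)-one F6.
   - TsOH in toluene over 4 Å molecular sieves at 60 °C dehydrates F6 to 11.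

3. Step 4. Possible failures: 6-endo-dig closure to the isomeric pyranone, silver-induced isomerisation or aromatisation of the diene, or decomposition of the labile product on the catalyst.

   Fallback, from 10 back to 11: iodolactonisation (I2, NaHCO3, MeCN, 0 °C, dark) closes the five-membered ring by anti addition to give (3E)-3-(1-iodobutylidene)-4,5-dihydro-2-benzofuran-1(3H)-one F7. Stereoretentive hydrodeiodination (Bu3SnH, Pd(PPh3)4, THF, 23 °C) then gives 11.

**Further compounds**

F1 | step 5 | ent-12, mirror image of the target, (3aS,7aR,6′R,7′S) | CCC/C=C1\OC(=O)C2=C1CC[C@@H]1[C@H]2[C@@]23CCC=C[C@@]12C(=O)O/C3=C\CCC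
F2 | step 2 | (3E)-3-(methoxycarbonyl)-2-methylidenehexa-3,5-dienoic acid | COC(=O)/C(C(=C)C(O)=O)=C/C=C
F3 | step 2 | 2-(methoxycarbonyl)cyclohexa-1,3-diene-1-carboxylic acid | COC(=O)C1=C(C(O)=O)CCC=C1
F4 | step 2 | methyl 2-(chlorocarbonyl)cyclohexa-1,5-diene-1-carboxylate | COC(=O)C1=C(C(Cl)=O)CCC=C1
F5 | step 2 | methyl 2-pentanoylcyclohexa-1,5-diene-1-carboxylate | COC(=O)C1=C(C(=O)CCCC)CCC=C1
F6 | step 2 | 3-butyl-3-hydroxy-4,5-dihydro-2-benzofuran-1(3H)-one (racemic) | CCCCC1(O)OC(=O)C2=C1CCC=C2
F7 | step 4 | (3E)-3-(1-iodobutylidene)-4,5-dihydro-2-benzofuran-1(3H)-one | CCC/C(I)=C1\OC(=O)C2=C1CCC=C2
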